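**Plan**

- Ring numbering (bibenzyl): ring A carries the bridge at C1, OH at C3, OMe at C5; ring B carries the bridge at C1', OH at C2', a benzyl at C5'. The retrosynthesis first cuts the two aryl–CH2 bonds at A-C2 and A-C6 (twofold Friedel–Crafts benzylation of the electron-rich ring A).
- Enabling feature: ring B is a phenol with the bridge ortho (C1') and a benzyl para (C5') to the C2' hydroxyl, which is the dehydrogenated form of a 6-alkyl-4-benzylcyclohex-2-enone. Ring B is therefore cut at C5'–C6' (Michael) and C3'–C4' (aldol) into a 3-arylpropanal and a ring-A α-methylene methyl ketone.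
- The α-methylene ketone is cut at its exocyclic CH2 (Mannich) and at the Cα–CH2 bond to an acetoacetate and a ring-A phenethyl bromide, which comes from the ring-A benzaldehyde by one-carbon homologation.
- Forward: ring A is aromatic from the start and its side chain is built in steps 1–6. Ring B is closed as a cyclohexenone in step 8 and aromatised in step 9; the benzyl ethers fall in step 10 and ring A is benzylated twice in step 11.
- Stereochemistry: the target has no stereocentre; the two sp3 centres made in step 8 are erased in step 9.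

Key step: step 8

Remark: the target is achiral (no stereocentre, no stereogenic double bond or axis), so the "single enantiomer" is the compound itself and no step has to control configuration. The compounds marked as starting materials in the compound list are assumed to be purchasable.

**Route**

Step 1
Reactants: 1 3-hydroxy-5-methoxybenzaldehyde
Product: 2 3-(benzyloxy)-5-methoxybenzaldehyde
Conditions: BnBr, K2CO3, DMF, rt
Reagents that add atoms: benzyl bromide, BrCc1ccccc1
Why: Williamson ether synthesis on the phenoxide; the benzyl ether should survive every later step and is removed in step 10 together with the second one.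

Step 2
Reactants: 2 3-(benzyloxy)-5-methoxybenzaldehyde
Product: 3 1-(benzyloxy)-3-ethenyl-5-methoxybenzene
Conditions: Ph3PCH3Br, KOtBu, THF, 0 °C to rt
Reagents that add atoms: methyltriphenylphosphonium bromide, C[P+](c1ccccc1)(c1ccccc1)c1ccccc1.[Br-]
Why: Wittig methylenation of an unhindered, non-enolisable aromatic aldehyde with the unstabilised ylide adds the one carbon needed for the two-carbon bridge.

Step 3
Reactants: 3 1-(benzyloxy)-3-ethenyl-5-methoxybenzene
Product: 5 2-[3-(benzyloxy)-5-methoxyphenyl]ethan-1-ol, via alkylborane 4 (not isolated)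
Conditions: 9-BBN, THF, 0 °C to rt; then NaOH aq., H2O2, 0 °C to rt
Reagents that add atoms: hydrogen peroxide, OO (9-borabicyclo[3.3.1]nonane, B1C2CCCC1CCC2, adds atoms only to intermediate 4)
Why: Hydroboration–oxidation with 9-BBN places boron on the terminal carbon of the styrene, and alkaline peroxide turns the C–B bond into the primary alcohol without touching the aryl ethers.

Step 4
Reactants: 5 2-[3-(benzyloxy)-5-methoxyphenyl]ethan-1-ol
Product: 6 1-(benzyloxy)-3-(2-bromoethyl)-5-methoxybenzene
Conditions: CBr4, PPh3, CH2Cl2, 0 °C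
Reagents that add atoms: carbon tetrabromide, BrC(Br)(Br)Br
Why: Appel reaction; bromide displaces the alkoxyphosphonium group of the primary alcohol by SN2 under neutral conditions that leave the ethers intact.

Step 5
Reactants: 6 1-(benzyloxy)-3-(2-bromoethyl)-5-methoxybenzene; 7 ethyl acetoacetate
Product: 8 ethyl 2-acetyl-4-[3-(benzyloxy)-5-methoxyphenyl]butanoate (racemic)
Conditions: 7 (1.5 equiv), NaH, THF/DMF, 0 °C; then 6, NaI (cat.), 60 °C
Reagents that add atoms: none
Why: Acetoacetic ester alkylation; the soft sodium enolate displaces the primary halide at carbon, the excess of 7 should suppress dialkylation, and the weakly basic enolate limits E2 loss of HBr.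

Step 6
Reactants: 8 ethyl 2-acetyl-4-[3-(benzyloxy)-5-methoxyphenyl]butanoate
Product: 10 5-[3-(benzyloxy)-5-methoxyphenyl]-3-methylidenepentan-2-one, via keto acid 9 (not isolated)
Conditions: KOH, MeOH/H2O, rt; HCl to pH 4–5, 0 °C; then 37% aq. CH2O, Et2NH, THF, rt
Reagents that add atoms: formaldehyde, C=O (potassium hydroxide, [K+].[OH-], supplies the carboxyl OH of intermediate 9)
Why: Saponification gives the β-keto acid, which undergoes decarboxylative Mannich methylenation (aminomethylation, then loss of CO2 and diethylamine), so the methylene can only end up on the carbon that carried the carboxyl group; the enone is used at once because α-alkyl vinyl ketones dimerise on standing.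

Step 7
Reactants: 11 1-(benzyloxy)-4-iodobenzene; 12 prop-2-en-1-ol (allyl alcohol)
Product: 13 3-[4-(benzyloxy)phenyl]propanal
Conditions: Pd(OAc)2 (cat.), n-Bu4NCl, NaHCO3, DMF, 40 °C
Reagents that add atoms: none
Why: Heck reaction under ligand-free phase-transfer conditions; arylpalladium adds to the terminal alkene carbon and β-hydride elimination toward the carbinol carbon gives an enol that tautomerises to the 3-arylpropanal.

Step 8
Reactants: 10 5-[3-(benzyloxy)-5-methoxyphenyl]-3-methylidenepentan-2-one; 13 3-[4-(benzyloxy)phenyl]propanal (1.3 equiv)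
Product: 15 4-[4-(benzyloxy)benzyl]-6-{2-[3-(benzyloxy)-5-methoxyphenyl]ethyl}cyclohex-2-en-1-one as a diastereomer mixture, via keto aldehyde 14 (not isolated)
Conditions: Et2NH (0.3 equiv), MeCN, rt; then KOH aq., n-Bu4NOH (cat.), THF/Et2O, reflux
Reagents that add atoms: none
Why: Diethylamine converts 13 into an enamine whose β-carbon adds to the terminal methylene carbon of 10 (Michael addition, forming C5'–C6'), and hydrolysis releases the amine and keto aldehyde 14; under hydroxide the methyl-ketone enolate of 14 attacks the aldehyde and the aldol loses water (forming C3'–C4' as the ring C=C). The closest known reaction type is the amine-catalysed Robinson annulation of unbranched aldehydes with vinyl ketones to 4-substituted cyclohex-2-enones, which extends to α-substituted vinyl ketones in the Stork enamine manifold. Ring B closes in the 6-(enolendo)-exo-trig aldol mode. The two new stereocentres (C4 from the conjugate addition, C6 from protonation) are formed without control and both are deleted on aromatisation, so a diastereomer mixture is acceptable. The step needs cross-Michael addition to win over self-aldol of 13 and needs a single ring-closure mode: the enone is the best electrophile present for the soft enamine, and only methyl-ketone-onto-aldehyde gives a six-membered ring (the alternatives would be four-membered), which places the bridge at C6 and the benzyl at C4 of the enone, ortho and para to the future phenol oxygen.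

Step 9
Reactants: 15 4-[4-(benzyloxy)benzyl]-6-{2-[3-(benzyloxy)-5-methoxyphenyl]ethyl}cyclohex-2-en-1-one
Product: 16 4-[4-(benzyloxy)benzyl]-2-{2-[3-(benzyloxy)-5-methoxyphenyl]ethyl}phenol
Conditions: Pd(TFA)2 (5 mol %), 2-(dimethylamino)pyridine (10 mol %), TsOH·H2O (20 mol %), O2 (1 atm), DMSO, 80 °C
Reagents that add atoms: none
Why: Aerobic palladium(II)-catalysed dehydrogenation of a cyclohexenone; the Pd enolate undergoes β-hydride elimination to a dienone that tautomerises to the phenol, O2 reoxidises Pd(0), and the aryl benzyl ethers and diarylmethane CH2 groups should not be affected.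

Step 10
Reactants: 16 4-[4-(benzyloxy)benzyl]-2-{2-[3-(benzyloxy)-5-methoxyphenyl]ethyl}phenol
Product: 17 3-{2-[2-hydroxy-5-(4-hydroxybenzyl)phenyl]ethyl}-5-methoxyphenol
Conditions: H2 (1 atm), 10% Pd/C, EtOAc/MeOH, rt
Reagents that add atoms: none
Why: Catalytic hydrogenolysis cleaves both aryl benzyl ethers at the benzylic C–O bond, while the aryl methyl ether and the diarylmethane and bibenzyl C–C bonds are inert.

Step 11
Reactants: 17 3-{2-[2-hydroxy-5-(4-hydroxybenzyl)phenyl]ethyl}-5-methoxyphenol; 18 4-hydroxybenzyl alcohol (2.2 equiv)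
Product: 19 3-{2-[2-hydroxy-5-(4-hydroxybenzyl)phenyl]ethyl}-2,4-bis(4-hydroxybenzyl)-5-methoxyphenol (CNP0134121.0)
Conditions: 18 (slow addition), TsOH·H2O (10 mol %), 1,4-dioxane, 60 °C
Reagents that add atoms: none
Why: Twofold Friedel–Crafts alkylation through the 4-hydroxybenzyl cation (protonated p-quinone methide); ring A is by far the most nucleophilic arene in 17, and A-C2 and A-C6 are each para to one oxygen and ortho to the other, the sites where 5-alkylresorcinol monoethers are substituted in preference to the position between the two oxygens, while slow addition of 18 should limit its self-condensation.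

**Compound list**

1 | 3-hydroxy-5-methoxybenzaldehyde | COc1cc(O)cc(C=O)c1 | starting material
2 | 3-(benzyloxy)-5-methoxybenzaldehyde | COc1cc(OCc2ccccc2)cc(C=O)c1 | intermediate
3 | 1-(benzyloxy)-3-ethenyl-5-methoxybenzene | COc1cc(OCc2ccccc2)cc(C=C)c1 | intermediate
4 | 9-{2-[3-(benzyloxy)-5-methoxyphenyl]ethyl}-9-borabicyclo[3.3.1]nonane (not isolated) | COc1cc(OCc2ccccc2)cc(CCB2C3CCCC2CCC3)c1 | intermediate
5 | 2-[3-(benzyloxy)-5-methoxyphenyl]ethan-1-ol | COc1cc(OCc2ccccc2)cc(CCO)c1 | intermediate
6 | 1-(benzyloxy)-3-(2-bromoethyl)-5-methoxybenzene | COc1cc(OCc2ccccc2)cc(CCBr)c1 | intermediate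
7 | ethyl acetoacetate | CCOC(=O)CC(C)=O | starting material
8 | ethyl 2-acetyl-4-[3-(benzyloxy)-5-methoxyphenyl]butanoate (racemic) | CCOC(=O)C(CCc1cc(OC)cc(OCc2ccccc2)c1)C(C)=O | intermediate
9 | 2-acetyl-4-[3-(benzyloxy)-5-methoxyphenyl]butanoic acid (racemic, not isolated) | OC(=O)C(CCc1cc(OC)cc(OCc2ccccc2)c1)C(C)=O | intermediate
10 | 5-[3-(benzyloxy)-5-methoxyphenyl]-3-methylidenepentan-2-one | CC(=O)C(=C)CCc1cc(OC)cc(OCc2ccccc2)c1 | intermediate
11 | 1-(benzyloxy)-4-iodobenzene | Ic1ccc(OCc2ccccc2)cc1 | starting material
12 | prop-2-en-1-ol | C=CCO | starting material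
13 | 3-[4-(benzyloxy)phenyl]propanal | O=CCCc1ccc(OCc2ccccc2)cc1 | intermediate
14 | 2-[4-(benzyloxy)benzyl]-4-{2-[3-(benzyloxy)-5-methoxyphenyl]ethyl}-5-oxohexanal (diastereomer mixture, not isolated) | CC(=O)C(CCc1cc(OC)cc(OCc2ccccc2)c1)CC(C=O)Cc1ccc(OCc2ccccc2)cc1 | intermediate
15 | 4-[4-(benzyloxy)benzyl]-6-{2-[3-(benzyloxy)-5-methoxyphenyl]ethyl}cyclohex-2-en-1-one (diastereomer mixture) | O=C1C=CC(Cc2ccc(OCc3ccccc3)cc2)CC1CCc1cc(OC)cc(OCc2ccccc2)c1 | intermediate
16 | 4-[4-(benzyloxy)benzyl]-2-{2-[3-(benzyloxy)-5-methoxyphenyl]ethyl}phenol | Oc1ccc(Cc2ccc(OCc3ccccc3)cc2)cc1CCc1cc(OC)cc(OCc2ccccc2)c1 | intermediate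
17 | 3-{2-[2-hydroxy-5-(4-hydroxybenzyl)phenyl]ethyl}-5-methoxyphenol | COc1cc(O)cc(CCc2cc(Cc3ccc(O)cc3)ccc2O)c1 | intermediate
18 | 4-hydroxybenzyl alcohol | OCc1ccc(O)cc1 | starting material
19 | 3-{2-[2-hydroxy-5-(4-hydroxybenzyl)phenyl]ethyl}-2,4-bis(4-hydroxybenzyl)-5-methoxyphenol | COc1cc(O)c(Cc2ccc(O)cc2)c(CCc2cc(Cc3ccc(O)cc3)ccc2O)c1Cc1ccc(O)cc1 | target

**Step count and risks**

Total step count: 11. Longest linear sequence: 10 steps (steps 1–6 and 8–11, from 1); step 7 is a one-step branch.

Steps most likely to fail:

1. Step 11. Site control in the double Friedel–Crafts alkylation may be lost: attack at A-C4 between the two oxygens, a third benzylation, attack on the free ortho position of ring B, acid-induced migration of benzyl groups, or self-condensation of 18. The fallback sets out from 16 and comes back at 19, fixing the positions of the new C–C bonds by halogens. The free phenol of 16 is benzylated (BnBr, K2CO3, DMF) to 1-(benzyloxy)-3-(2-{2-(benzyloxy)-5-[4-(benzyloxy)benzyl]phenyl}ethyl)-5-methoxybenzene F1. N-Bromosuccinimide (2 equiv, MeCN, 0 °C) should brominate only the doubly activated ring A, at the two positions para to an oxygen and ortho to the bridge, giving 1-(benzyloxy)-3-(2-{2-(benzyloxy)-5-[4-(benzyloxy)benzyl]phenyl}ethyl)-2,4-dibromo-5-methoxybenzene F2. From commercial 4-(benzyloxy)benzyl chloride and zinc dust (LiCl, THF) is made [4-(benzyloxy)benzyl]zinc chloride F3. A twofold Negishi coupling of F2 with F3 (Pd(OAc)2, SPhos, THF, 60 °C) should give 1-(benzyloxy)-2,4-bis[4-(benzyloxy)benzyl]-3-(2-{2-(benzyloxy)-5-[4-(benzyloxy)benzyl]phenyl}ethyl)-5-methoxybenzene F4. Hydrogenolysis of all five benzyl ethers (H2, Pd/C, EtOAc/MeOH) then gives 19.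

2. Step 8. Self-aldol condensation of the unbranched aldehyde may outrun its conjugate addition to the α-branched, less electrophilic enone, and the enone may dimerise while it waits. The fallback sets out from 13 (with 10) and comes back at 15, keeping the same two bonds but making the nucleophile stoichiometrically beforehand. Aldehyde 13 is condensed with pyrrolidine (K2CO3, Et2O, 0 °C) to 1-{(1E)-3-[4-(benzyloxy)phenyl]prop-1-en-1-yl}pyrrolidine F5, so that no free aldehyde is present alongside amine. F5 is added to 10 in dioxane at rt (Stork enamine Michael addition), and heating with AcOH/NaOAc/H2O hydrolyses the adduct to keto aldehyde 14 and closes it to 15.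

3. Step 6. The β-keto acid may simply decarboxylate before aminomethylation, giving the saturated methyl ketone, and the product enone may add amine or dimerise. The fallback sets out from 6 and comes back at 10. Bromide 6 alkylates the sodium salt of commercial diethyl (2-oxopropyl)phosphonate (NaH, NaI cat., DMF, 60 °C) to diethyl {5-[3-(benzyloxy)-5-methoxyphenyl]-2-oxopentan-3-yl}phosphonate F6. A Horner–Wadsworth–Emmons reaction of F6 with aqueous formaldehyde (K2CO3, THF/H2O, rt) then installs the methylene group regiospecifically and gives 10 under conditions where no keto acid is involved.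

Further compounds
F1 | step 11 | 1-(benzyloxy)-3-(2-{2-(benzyloxy)-5-[4-(benzyloxy)benzyl]phenyl}ethyl)-5-methoxybenzene | COc1cc(OCc2ccccc2)cc(CCc2cc(Cc3ccc(OCc4ccccc4)cc3)ccc2OCc2ccccc2)c1
F2 | step 11 | 1-(benzyloxy)-3-(2-{2-(benzyloxy)-5-[4-(benzyloxy)benzyl]phenyl}ethyl)-2,4-dibromo-5-methoxybenzene | COc1cc(OCc2ccccc2)c(Br)c(CCc2cc(Cc3ccc(OCc4ccccc4)cc3)ccc2OCc2ccccc2)c1Br
F3 | step 11 | [4-(benzyloxy)benzyl]zinc chloride | Cl[Zn]Cc1ccc(OCc2ccccc2)cc1
F4 | step 11 | 1-(benzyloxy)-2,4-bis[4-(benzyloxy)benzyl]-3-(2-{2-(benzyloxy)-5-[4-(benzyloxy)benzyl]phenyl}ethyl)-5-methoxybenzene | COc1cc(OCc2ccccc2)c(Cc2ccc(OCc3ccccc3)cc2)c(CCc2cc(Cc3ccc(OCc4ccccc4)cc3)ccc2OCc2ccccc2)c1Cc1ccc(OCc2ccccc2)cc1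
F5 | step 8 | 1-{(1E)-3-[4-(benzyloxy)phenyl]prop-1-en-1-yl}pyrrolidine | C(=C/N1CCCC1)\Cc1ccc(OCc2ccccc2)cc1
F6 | step 6 | diethyl {5-[3-(benzyloxy)-5-methoxyphenyl]-2-oxopentan-3-yl}phosphonate | CCOP(=O)(OCC)C(CCc1cc(OC)cc(OCc2ccccc2)c1)C(C)=O
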